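The seven-membered ring is cut at C10–C1. C10 is its only functionalised carbon and sits on ring-fusion carbon C9, so an acyl radical at C10 can reach C1, the alkene terminus of the C4(Me2)–C3–C2=C1 chain held cis on C5 of the cyclopentane. One tin-mediated 7-endo closure forms the ring and leaves the C10 ketone needed for the final methylenation, without touching C9. The precursor 26 is a fully elaborated cyclopentane: C8 quaternary centre with the acetoxymethyl/butyrolactone side chain, a C9 phenyl selenoester and a cis 1,1-dimethylbut-3-enyl group on C5.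

Key step: step 15

Remark: atoms carry the hydroazulene labels C1–C10; C11 is the side-chain CH on C8, C12 the lactone CH, C13 the acetoxymethyl carbon, C14 the lactone OCH2 carbon. The imine Michael addition of step 3 is assumed to take the usual compact course with internal N–H transfer.

Step 1
Reactants: 1 (tert-butyldimethylsilyloxy)acetaldehyde; 2 nitromethane
Product: 4 (E)-tert-butyldimethyl[(3-nitroprop-2-en-1-yl)oxy]silane, via nitro alcohol 3 (not isolated)
Conditions: MeNO2 (solvent), Et3N (cat.), rt; concentrate; then MsCl, Et3N, CH2Cl2, −10 °C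
Reagents that add atoms: none
Why: Henry (nitroaldol) addition followed by mesylation and E1cB elimination should give the conjugated nitroalkene as its more stable E isomer.

Step 2
Reactants: 5 2-methylcyclopentanone (racemic); 6 (R)-1-phenylethylamine
Product: 7 (R)-N-(2-methylcyclopentylidene)-1-phenylethan-1-amine (mixture at C2 and C=N)
Conditions: TsOH·H2O (cat.), toluene, reflux, Dean–Stark
Reagents that add atoms: none
Why: Acid-catalysed imine condensation; the ring stereocentre of 5 does not matter because it is erased through the secondary enamine tautomer in step 3.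

Step 3
Reactants: 7 chiral imine; 4 nitroalkene
Product: 9 (S)-2-[(S)-1-(tert-butyldimethylsilyloxy)-3-nitropropan-2-yl]-2-methylcyclopentan-1-one, via Michael adduct imine 8 (not isolated)
Conditions: THF, −20 °C → rt; then aq. AcOH–NaOAc (pH 4–5), THF, rt
Reagents that add atoms: water, SMILES O
Why: d'Angelo-type Michael addition of a chiral imine through its more substituted secondary enamine: the nitroalkene should approach the enamine face anti to the phenyl group in a compact chair-like array (nitro-bearing carbon over nitrogen for N–H transfer, CH2OTBS exo), which sets C8 and C11 together, and buffered hydrolysis then releases the ketone and the auxiliary amine.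

Step 4
Reactants: 9 nitro ketone
Product: 11 (R)-3-(tert-butyldimethylsilyloxy)-2-[(S)-1-methyl-2-oxocyclopentyl]propanal, via sodium nitronate 10 (not isolated)
Conditions: NaOMe (1.05 equiv), MeOH, 0 °C; then O3, MeOH/CH2Cl2, −78 °C; pH 7 buffer
Reagents that add atoms: ozone, SMILES [O-][O+]=O
Why: Nef-type conversion by ozonolysis of the nitronate C=N bond; deprotonation occurs at C12 and not at C11, and the cold buffered work-up should keep the new α-stereocentre of the hindered aldehyde intact.

Step 5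
Reactants: 11 aldehyde
Product: 12 methyl (2Z,4R)-5-(tert-butyldimethylsilyloxy)-4-[(S)-1-methyl-2-oxocyclopentyl]pent-2-enoate
Conditions: (CF3CH2O)2P(O)CH2CO2Me, KN(SiMe3)2, 18-crown-6, THF, −78 °C
Reagents that add atoms: methyl bis(2,2,2-trifluoroethyl)phosphonoacetate, SMILES COC(=O)CP(=O)(OCC(F)(F)F)OCC(F)(F)F
Why: Still–Gennari olefination, which is Z-selective for α-branched aldehydes and gives the cis enoate needed for lactonisation, while the low temperature protects C11.

Step 6
Reactants: 12 Z-enoate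
Product: 14 (R)-5-[(S)-1-methyl-2-oxocyclopentyl]-5,6-dihydro-2H-pyran-2-one, via hydroxy ester 13 (not isolated)
Conditions: HF·pyridine, THF, 0 °C → rt; then PPTS (cat.), toluene, 60 °C
Reagents that add atoms: none
Why: Fluoride desilylation frees the C13 hydroxyl, which lactonises onto the cis ester (acid-catalysed transesterification) to give the unsaturated six-membered lactone without touching a stereocentre.

Step 7
Reactants: 14 unsaturated lactone
Product: 15 (4R,5R)-4-(hydroxymethyl)-5-[(S)-1-methyl-2-oxocyclopentyl]tetrahydro-2H-pyran-2-one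
Conditions: MeOH, benzophenone (0.3 equiv), hν (350 nm), degassed, rt
Reagents that add atoms: methanol, SMILES CO
Why: Benzophenone-sensitised radical hydroxymethylation (conjugate addition of the hydroxymethyl radical from methanol) of an unsaturated lactone: the radical should add to the β-carbon C12 anti to the bulky group on the neighbouring C11, giving the 4,5-trans lactone and with it the C12 configuration of the target.

Step 8
Reactants: 15 hydroxymethyl lactone
Product: 17 (R)-2-[(S)-1-methyl-2-oxocyclopentyl]-2-[(R)-5-oxotetrahydrofuran-3-yl]ethyl acetate, via hydroxy lactone 16 (not isolated)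
Conditions: PPTS (cat.), CH2Cl2, rt; then Ac2O, pyridine, DMAP (cat.), 0 °C → rt
Reagents that add atoms: acetic anhydride, SMILES CC(=O)OC(C)=O
Why: Acid-catalysed translactonisation moves the acyl group from the C13 oxygen to the C14 oxygen because the five-membered lactone is the more stable one, and acetylation of the freed primary C13 alcohol fixes the side chain.

Step 9
Reactants: 17 ketone
Product: 18 (R)-2-[(S)-1-methyl-2-{[(trifluoromethyl)sulfonyl]oxy}cyclopent-2-en-1-yl]-2-[(R)-5-oxotetrahydrofuran-3-yl]ethyl acetate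
Conditions: Tf2O, 2,6-di-tert-butyl-4-methylpyridine, CH2Cl2, 0 °C → rt
Reagents that add atoms: trifluoromethanesulfonic anhydride, SMILES O=S(=O)(OS(=O)(=O)C(F)(F)F)C(F)(F)F
Why: Electrophilic enol triflate formation without an enolate base, so lactone and acetate are not deprotonated; only C5 carries α-hydrogens, so one regioisomer can form.

Step 10
Reactants: 18 enol triflate
Product: 19 4-methoxybenzyl (S)-5-{(R)-2-acetoxy-1-[(R)-5-oxotetrahydrofuran-3-yl]ethyl}-5-methylcyclopent-1-ene-1-carboxylate
Conditions: Pd(OAc)2 (10 mol %), PPh3, Et3N, CO (1 atm), 4-methoxybenzyl alcohol, DMF, 60 °C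
Reagents that add atoms: carbon monoxide, SMILES [C-]#[O+]; 4-methoxybenzyl alcohol, SMILES COc1ccc(CO)cc1
Why: Palladium-catalysed alkoxycarbonylation of the enol triflate installs C10 as an unsaturated ester whose 4-methoxybenzyl group can later be removed by acid alone.

Step 11
Reactants: 20 2,2-dimethylpent-4-enoic acid; 21 N-hydroxyphthalimide
Product: 22 1,3-dioxoisoindolin-2-yl 2,2-dimethylpent-4-enoate
Conditions: N,N'-diisopropylcarbodiimide, DMAP (cat.), CH2Cl2, rt
Reagents that add atoms: none
Why: Steglich-type carbodiimide esterification gives the redox-active ester that serves as the tertiary radical precursor.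

Step 12
Reactants: 19 unsaturated ester; 22 redox-active ester (3 equiv)
Product: 23 4-methoxybenzyl (1R,2S,5R)-2-{(R)-2-acetoxy-1-[(R)-5-oxotetrahydrofuran-3-yl]ethyl}-2-methyl-5-(2-methylpent-4-en-2-yl)cyclopentane-1-carboxylate
Conditions: Ru(bpy)3(PF6)2 (1 mol %), Hantzsch ester (3 equiv), i-Pr2NEt·HBF4 (1 equiv), CH2Cl2, blue LEDs, rt
Reagents that add atoms: none
Why: Photoredox decarboxylative Giese addition: the nucleophilic tertiary 1,1-dimethylbut-3-enyl radical (the stable member of its homoallyl manifold) should add to the β-carbon C5 on the face of the C8 methyl group, away from the larger side chain, and the C9 radical should then take up hydrogen from the face opposite the new tert-alkyl group, which places the ester cis to it.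

Step 13
Reactants: 23 4-methoxybenzyl ester
Product: 24 (1R,2S,5R)-2-{(R)-2-acetoxy-1-[(R)-5-oxotetrahydrofuran-3-yl]ethyl}-2-methyl-5-(2-methylpent-4-en-2-yl)cyclopentane-1-carboxylic acid
Conditions: TFA, anisole, CH2Cl2, 0 °C
Reagents that add atoms: none
Why: Acidolysis of the 4-methoxybenzyl ester through the stabilised benzylic cation (trapped by anisole) frees the acid without base, so C9 cannot epimerise and acetate, lactone and alkene stay intact.

Step 14
Reactants: 24 carboxylic acid; 25 diphenyl diselenide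
Product: 26 Se-phenyl (1R,2S,5R)-2-{(R)-2-acetoxy-1-[(R)-5-oxotetrahydrofuran-3-yl]ethyl}-2-methyl-5-(2-methylpent-4-en-2-yl)cyclopentane-1-carboselenoate
Conditions: Bu3P, CH2Cl2, rt
Reagents that add atoms: none
Why: Phosphine–diselenide selenoesterification (acyloxyphosphonium attacked by benzeneselenolate) runs under neutral conditions and should leave the C9 configuration unchanged.

Step 15
Reactants: 26 phenyl selenoester
Product: 27 (R)-2-[(3S,3aR,8aR)-3,8,8-trimethyl-4-oxodecahydroazulen-3-yl]-2-[(R)-5-oxotetrahydrofuran-3-yl]ethyl acetate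
Conditions: Bu3SnH (1.3 equiv, syringe pump), AIBN (cat.), benzene, 80 °C, 0.005 M
Reagents that add atoms: none
Why: The stannyl radical abstracts the phenylseleno group to give the acyl radical at C10, which adds to the terminal alkene carbon C1, and the secondary C2 radical is then reduced by Bu3SnH to carry the chain. The closest known reaction type is the tin-hydride cyclisation of selenoester-derived acyl radicals onto unactivated alkenes. The seven-membered ring closes in the 7-endo-trig mode. No stereocentre is formed, and C9 keeps its configuration because the acyl σ-radical never planarises it. The step needs 7-endo closure to beat 6-exo closure, loss of CO and direct reduction: attack at the unsubstituted terminus is the usual preference of acyl radicals, a 6-exo adduct (a β-keto primary radical) should ring-expand by 1,2-acyl shift to the same C2 radical, and the cis C9/C5 arrangement with the gem-dimethyl group on C4 holds the ends close while slow stannane addition at high dilution suppresses early reduction.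

Step 16
Reactants: 27 ketone
Product: 28 (R)-2-[(3R,3aS,8aR)-3,8,8-trimethyl-4-methylidenedecahydroazulen-3-yl]-2-[(R)-5-oxotetrahydrofuran-3-yl]ethyl acetate
Conditions: Zn, CH2Br2, TiCl4, THF/CH2Cl2, 0 °C → rt
Reagents that add atoms: dibromomethane, SMILES BrCBr
Why: Lombardo–Takai methylenation: the non-basic zinc–titanium methylene reagent should convert the hindered, enolisable C10 ketone into the exocyclic alkene without epimerising C9 and without attacking acetate or lactone.

Compound list
1 | (tert-butyldimethylsilyloxy)acetaldehyde | CC(C)(C)[Si](C)(C)OCC=O | starting material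
2 | nitromethane | C[N+](=O)[O-] | starting material
3 | 1-(tert-butyldimethylsilyloxy)-3-nitropropan-2-ol (racemic) | CC(C)(C)[Si](C)(C)OCC(O)C[N+](=O)[O-] | intermediate
4 | (E)-tert-butyldimethyl[(3-nitroprop-2-en-1-yl)oxy]silane | CC(C)(C)[Si](C)(C)OC/C=C/[N+](=O)[O-] | intermediate
5 | 2-methylcyclopentanone (racemic) | CC1CCCC1=O | starting material
6 | (R)-1-phenylethylamine | C[C@@H](N)c1ccccc1 | starting material
7 | (R)-N-(2-methylcyclopentylidene)-1-phenylethan-1-amine | C[C@@H](N=C1CCCC1C)c1ccccc1 | intermediate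
8 | (R)-N-{(S)-2-[(S)-1-(tert-butyldimethylsilyloxy)-3-nitropropan-2-yl]-2-methylcyclopentylidene}-1-phenylethan-1-amine | C[C@@H](N=C1CCC[C@@]1(C)[C@H](CO[Si](C)(C)C(C)(C)C)C[N+](=O)[O-])c1ccccc1 | intermediate
9 | (S)-2-[(S)-1-(tert-butyldimethylsilyloxy)-3-nitropropan-2-yl]-2-methylcyclopentan-1-one | O=C1CCC[C@@]1(C)[C@H](CO[Si](C)(C)C(C)(C)C)C[N+](=O)[O-] | intermediate
10 | sodium nitronate of 9 | O=C1CCC[C@@]1(C)[C@H](CO[Si](C)(C)C(C)(C)C)C=[N+]([O-])[O-].[Na+] | intermediate
11 | (R)-3-(tert-butyldimethylsilyloxy)-2-[(S)-1-methyl-2-oxocyclopentyl]propanal | O=C1CCC[C@@]1(C)[C@H](CO[Si](C)(C)C(C)(C)C)C=O | intermediate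
12 | methyl (2Z,4R)-5-(tert-butyldimethylsilyloxy)-4-[(S)-1-methyl-2-oxocyclopentyl]pent-2-enoate | O=C1CCC[C@@]1(C)[C@H](CO[Si](C)(C)C(C)(C)C)/C=C\C(=O)OC | intermediate
13 | methyl (2Z,4R)-5-hydroxy-4-[(S)-1-methyl-2-oxocyclopentyl]pent-2-enoate | O=C1CCC[C@@]1(C)[C@H](CO)/C=C\C(=O)OC | intermediate
14 | (R)-5-[(S)-1-methyl-2-oxocyclopentyl]-5,6-dihydro-2H-pyran-2-one | O=C1CCC[C@@]1(C)[C@@H]1COC(=O)C=C1 | intermediate
15 | (4R,5R)-4-(hydroxymethyl)-5-[(S)-1-methyl-2-oxocyclopentyl]tetrahydro-2H-pyran-2-one | O=C1CCC[C@@]1(C)[C@@H]1COC(=O)C[C@H]1CO | intermediate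
16 | (S)-2-{(R)-2-hydroxy-1-[(R)-5-oxotetrahydrofuran-3-yl]ethyl}-2-methylcyclopentan-1-one | O=C1CCC[C@@]1(C)[C@H](CO)[C@@H]1COC(=O)C1 | intermediate
17 | (R)-2-[(S)-1-methyl-2-oxocyclopentyl]-2-[(R)-5-oxotetrahydrofuran-3-yl]ethyl acetate | O=C1CCC[C@@]1(C)[C@H](COC(C)=O)[C@@H]1COC(=O)C1 | intermediate
18 | (R)-2-[(S)-1-methyl-2-{[(trifluoromethyl)sulfonyl]oxy}cyclopent-2-en-1-yl]-2-[(R)-5-oxotetrahydrofuran-3-yl]ethyl acetate | O=S(=O)(OC1=CCC[C@@]1(C)[C@H](COC(C)=O)[C@@H]1COC(=O)C1)C(F)(F)F | intermediate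
19 | 4-methoxybenzyl (S)-5-{(R)-2-acetoxy-1-[(R)-5-oxotetrahydrofuran-3-yl]ethyl}-5-methylcyclopent-1-ene-1-carboxylate | COc1ccc(COC(=O)C2=CCC[C@@]2(C)[C@H](COC(C)=O)[C@@H]2COC(=O)C2)cc1 | intermediate
20 | 2,2-dimethylpent-4-enoic acid | C=CCC(C)(C)C(=O)O | starting material
21 | N-hydroxyphthalimide | O=C1c2ccccc2C(=O)N1O | starting material
22 | 1,3-dioxoisoindolin-2-yl 2,2-dimethylpent-4-enoate | C=CCC(C)(C)C(=O)ON1C(=O)c2ccccc2C1=O | intermediate
23 | 4-methoxybenzyl (1R,2S,5R)-2-{(R)-2-acetoxy-1-[(R)-5-oxotetrahydrofuran-3-yl]ethyl}-2-methyl-5-(2-methylpent-4-en-2-yl)cyclopentane-1-carboxylate | C=CCC(C)(C)[C@@H]1CC[C@@](C)([C@H](COC(C)=O)[C@@H]2COC(=O)C2)[C@@H]1C(=O)OCc1ccc(OC)cc1 | intermediate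
24 | (1R,2S,5R)-2-{(R)-2-acetoxy-1-[(R)-5-oxotetrahydrofuran-3-yl]ethyl}-2-methyl-5-(2-methylpent-4-en-2-yl)cyclopentane-1-carboxylic acid | C=CCC(C)(C)[C@@H]1CC[C@@](C)([C@H](COC(C)=O)[C@@H]2COC(=O)C2)[C@@H]1C(=O)O | intermediate
25 | diphenyl diselenide | c1ccc(cc1)[Se][Se]c1ccccc1 | starting material
26 | Se-phenyl (1R,2S,5R)-2-{(R)-2-acetoxy-1-[(R)-5-oxotetrahydrofuran-3-yl]ethyl}-2-methyl-5-(2-methylpent-4-en-2-yl)cyclopentane-1-carboselenoate | C=CCC(C)(C)[C@@H]1CC[C@@](C)([C@H](COC(C)=O)[C@@H]2COC(=O)C2)[C@@H]1C(=O)[Se]c1ccccc1 | intermediate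
27 | (R)-2-[(3S,3aR,8aR)-3,8,8-trimethyl-4-oxodecahydroazulen-3-yl]-2-[(R)-5-oxotetrahydrofuran-3-yl]ethyl acetate | O=C1CCCC(C)(C)[C@@H]2CC[C@@](C)([C@H](COC(C)=O)[C@@H]3COC(=O)C3)[C@H]12 | intermediate
28 | (R)-2-[(3R,3aS,8aR)-3,8,8-trimethyl-4-methylidenedecahydroazulen-3-yl]-2-[(R)-5-oxotetrahydrofuran-3-yl]ethyl acetate (CNP0235949.1) | C=C1CCCC(C)(C)[C@@H]2CC[C@@](C)([C@H](COC(C)=O)[C@@H]3COC(=O)C3)[C@H]12 | target

Total step count: 16. Longest linear sequence: 14 steps (5 to 28 through steps 2–10 and 12–16).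

Steps most likely to fail

Step 15 (key ring closure). The acyl radical may lose CO or be reduced to the aldehyde faster than it closes the ring. The fallback closes the ring by metathesis instead of a radical. It sets out from acid 24, which is converted with EtSH, EDC·HCl and DMAP into the S-ethyl thioester F1. Liebeskind–Srogl coupling with tributyl(vinyl)stannane (Pd2(dba)3, tri(2-furyl)phosphine, copper thiophene-2-carboxylate C5H3CuO2S, THF, 50 °C) should give the vinyl ketone F2. Ring-closing metathesis with the second-generation Grubbs catalyst (CH2Cl2, 40 °C) should give the cycloheptenone F3, in which the vinyl carbon takes the place of C1. Hydrogenation (H2, Pd/C, EtOAc) comes back to the route at ketone 27.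

Step 12 (Giese addition). The tertiary radical may be reduced before it adds to the hindered β-carbon C5, and hydrogen delivery to C9 may occur from the wrong face. The fallback is a polar route that sets out from triflate 18 and comes back at acid 24. Carbonylation as in step 10 with 2,2,2-trichloroethanol gives the trichloroethyl enoate F4. A Mukaiyama–Michael addition of 2-methyl-1-(trimethylsilyloxy)prop-1-ene (TiCl4, CH2Cl2, −78 °C, cold buffered quench for kinetic C9 protonation) should give the aldehyde F5. Wittig reaction with Ph3P=CHOMe gives the enol ether F6, and aqueous HCl in THF hydrolyses it to the homologous aldehyde F7. Wittig methylenation (Ph3P=CH2) gives the alkene ester F8. Zn in AcOH then removes the trichloroethyl group and returns acid 24.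

Step 7 (photochemical hydroxymethylation). The cyclopentanone may undergo competing photochemistry (α-cleavage), or the facial selectivity at C12 may be incomplete. The fallback is ionic and sets out from lactone 14. Copper-catalysed conjugate addition of (isopropoxydimethylsilyl)methylmagnesium chloride (CuBr·SMe2, Me3SiCl, THF, −78 °C) anti to the C11 substituent should give the silane F9. Tamao oxidation (H2O2, KF, KHCO3, THF/MeOH) comes back to the route at alcohol 15.

Further compounds
F1 | step 15 | S-ethyl (1R,2S,5R)-2-{(R)-2-acetoxy-1-[(R)-5-oxotetrahydrofuran-3-yl]ethyl}-2-methyl-5-(2-methylpent-4-en-2-yl)cyclopentane-1-carbothioate | C=CCC(C)(C)[C@@H]1CC[C@@](C)([C@H](COC(C)=O)[C@@H]2COC(=O)C2)[C@@H]1C(=O)SCC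
F2 | step 15 | 1-[(1R,2S,5R)-2-{(R)-2-acetoxy-1-[(R)-5-oxotetrahydrofuran-3-yl]ethyl}-2-methyl-5-(2-methylpent-4-en-2-yl)cyclopentyl]prop-2-en-1-one | C=CCC(C)(C)[C@@H]1CC[C@@](C)([C@H](COC(C)=O)[C@@H]2COC(=O)C2)[C@@H]1C(=O)C=C
F3 | step 15 | (R)-2-[(3S,3aR,8aR)-3,8,8-trimethyl-4-oxo-1,2,3,3a,4,7,8,8a-octahydroazulen-3-yl]-2-[(R)-5-oxotetrahydrofuran-3-yl]ethyl acetate | O=C1C=CCC(C)(C)[C@@H]2CC[C@@](C)([C@H](COC(C)=O)[C@@H]3COC(=O)C3)[C@H]12
F4 | step 12 | 2,2,2-trichloroethyl (S)-5-{(R)-2-acetoxy-1-[(R)-5-oxotetrahydrofuran-3-yl]ethyl}-5-methylcyclopent-1-ene-1-carboxylate | O=C(OCC(Cl)(Cl)Cl)C1=CCC[C@@]1(C)[C@H](COC(C)=O)[C@@H]1COC(=O)C1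
F5 | step 12 | 2,2,2-trichloroethyl (1R,2S,5R)-2-{(R)-2-acetoxy-1-[(R)-5-oxotetrahydrofuran-3-yl]ethyl}-2-methyl-5-(2-methyl-1-oxopropan-2-yl)cyclopentane-1-carboxylate | O=CC(C)(C)[C@@H]1CC[C@@](C)([C@H](COC(C)=O)[C@@H]2COC(=O)C2)[C@@H]1C(=O)OCC(Cl)(Cl)Cl
F6 | step 12 | 2,2,2-trichloroethyl (1R,2S,5R)-2-{(R)-2-acetoxy-1-[(R)-5-oxotetrahydrofuran-3-yl]ethyl}-5-(4-methoxy-2-methylbut-3-en-2-yl)-2-methylcyclopentane-1-carboxylate (E/Z mixture) | COC=CC(C)(C)[C@@H]1CC[C@@](C)([C@H](COC(C)=O)[C@@H]2COC(=O)C2)[C@@H]1C(=O)OCC(Cl)(Cl)Cl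
F7 | step 12 | 2,2,2-trichloroethyl (1R,2S,5R)-2-{(R)-2-acetoxy-1-[(R)-5-oxotetrahydrofuran-3-yl]ethyl}-2-methyl-5-(2-methyl-4-oxobutan-2-yl)cyclopentane-1-carboxylate | O=CCC(C)(C)[C@@H]1CC[C@@](C)([C@H](COC(C)=O)[C@@H]2COC(=O)C2)[C@@H]1C(=O)OCC(Cl)(Cl)Cl
F8 | step 12 | 2,2,2-trichloroethyl (1R,2S,5R)-2-{(R)-2-acetoxy-1-[(R)-5-oxotetrahydrofuran-3-yl]ethyl}-2-methyl-5-(2-methylpent-4-en-2-yl)cyclopentane-1-carboxylate | C=CCC(C)(C)[C@@H]1CC[C@@](C)([C@H](COC(C)=O)[C@@H]2COC(=O)C2)[C@@H]1C(=O)OCC(Cl)(Cl)Cl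
F9 | step 7 | (4R,5R)-4-{[dimethyl(propan-2-yloxy)silyl]methyl}-5-[(S)-1-methyl-2-oxocyclopentyl]tetrahydro-2H-pyran-2-one | O=C1CCC[C@@]1(C)[C@@H]1COC(=O)C[C@H]1C[Si](C)(C)OC(C)C
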